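All runs are simulated with constants of no real substance; the scatter is artificial.

If you repeat this flask, watch the clock as well as the reagent.

- alder: left-handed substrate 0.030 M; right-handed substrate 0.030 M; reagent 3 equiv; free catalyst 0.048 mol%; run made earlier
- flask: left-handed substrate 0.030 M; reagent 3.00 equiv; free catalyst 0.095 mol%; right-handed substrate 0.030 M

alder run (percent of the left-handed substrate and right-handed substrate together charged)

| time / h | left-handed product / % |
|---|---|
| 0.417 | 0.8 |
| 0.667 | 1.2 |
| 1.00 | 2.0 |
| 1.33 | 2.8 |
| 2.00 | 3.7 |
| 3.00 | 5.3 |
| 5.00 | 7.7 |

(scatter of a reading: 0.3 percentage points)

- free catalyst is single-handed; left-handed substrate and right-handed substrate are mirror images of each other, charged as a racemate, each of them at the stated concentration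
- no earlier run changes the charge of free catalyst; that part of a forecast is a guess
- no earlier run changes the charge of reagent; that part of a forecast is a guess

- apparent order in reagent when 30 % of the left-handed substrate and right-handed substrate together are converted (percent change of the rate of making left-handed product for one percent more reagent charged)

Two chemists dispute the order in reagent. The first looks at reagent loss. If each converted substrate takes one reagent, the flask has used 20.0 % of its reagent charge at 30 % conversion. One percent more charged then means 1.25 percent more present. So a plain bimolecular step gives 1.25, and saturated catalyst gives less.

The second looks at the alder run. Its left-handed product came at 0.0200 h⁻¹ of the substrates charged in the first hours, but at 0.0120 h⁻¹ late on. Substrate loss covers part of that fall. What remains gives the catalyst fade rate, the fraction of catalyst activity lost per hour, 0.112 h⁻¹. It is a rough reading, since each point carries 0.3 percentage points.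

Fixed conversion means different times. Replace the alder curve by its mean rate and scale it to this flask's loading. If both substrates react alike, this flask reaches 30 % in about 4.92 h. One percent more reagent shortens that by about one percent, so the surviving catalyst activity at that point is higher by 0.551 percent. I side with the second chemist and reckon 1.80.

The forecast, on the first side, took 0.7, from 0 to 1.25, because saturation would “pull it towards 0”.

The flask gives 1.4, higher than the first view's 1.25 but lower than my 1.80.

    free catalyst + left-handed substrate ⇌ catalyst intermediate A (K = 13.0 M⁻¹, k = 20500 M⁻¹ h⁻¹)
    free catalyst + right-handed substrate ⇌ catalyst intermediate B (K = 34.0 M⁻¹, k = 1.40 × 10⁵ M⁻¹ h⁻¹)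
    reagent + catalyst intermediate A → free catalyst + left-handed product (k = 7700 M⁻¹ h⁻¹)
    reagent + catalyst intermediate B → free catalyst + right-handed product (k = 3500 M⁻¹ h⁻¹)
    free catalyst ⇌ dormant form (K = 8.70, k = 0.0612 h⁻¹)
    free catalyst → spent catalyst (k = 0.114 h⁻¹)

The first view keeps the early hours of this flask: at 2.50 h, catalyst intermediates A and B hold 39.5 % of the catalyst. The fade rate gives this flask a catalyst life of 8.93 h, shorter than the marked 25.0 h, and it puts 24.7 % of the catalyst still working at 12.5 h, where the flask has 29.5 % outside the off-cycle forms. At 25.0 h, spent catalyst is 62.2 % of the catalyst, while 46 % of the left-handed substrate charged and 59 % of the reagent charged remain.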